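**Retrosynthetic overview**

- The strategy rests on ring B: C2', C3' and C4' carry three contiguous oxygens, C5' and C6' are CH, and C1' is bonded to C2 of the chromone. A squarate-derived 2,3-dimethoxycyclobutenone supplies C2' to C5' with all three oxygens in place.
- The last disconnection is the 2'-O-methyl bond, giving the 2'-hydroxyflavone.
- Ring B is disconnected at C5'–C6' (Stille coupling) and C1'–C2' (6π electrocyclisation), giving 4-chloro-2,3-dimethoxycyclobutenone and the (E)-2-(2-stannylvinyl)chromone.
- The vinylstannane comes from the chromone-2-carbaldehyde (stannyl Takai-type olefination), this from the 2-methylchromone (SeO2), and this from the 2-hydroxyacetophenone and ethyl acetate. The chloride comes from dimethyl squarate.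
- Ring order: ring A is bought, ring C (pyranone) is closed first, ring B is built last.

Key step: step 7

Remark: the target has no stereocenter. The sp3 carbons of the cyclobutenone and cyclohexadienone intermediates are formed racemic and are lost on aromatisation; the E alkene of the vinylstannane is the only stereo-element the route sets.

**Step 1**
Reactants: 1 1-(2-hydroxy-4,5-dimethoxyphenyl)ethanone; 2 ethyl acetate
Product: 4 6,7-dimethoxy-2-methylchromen-4-one, via diketone 3 (not isolated)
Conditions: NaH, THF, 65 °C; then conc. HCl, AcOH, 100 °C
Reagents that add atoms: none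
Why: Claisen condensation of the acetophenone dianion with ethyl acetate should give the 1,3-diketone 3, and acid-catalysed cyclodehydration (phenol oxygen onto the distal carbonyl) closes ring C.

**Step 2**
Reactants: 4 6,7-dimethoxy-2-methylchromen-4-one
Product: 5 6,7-dimethoxy-4-oxochromene-2-carbaldehyde
Conditions: SeO2, xylene, reflux
Reagents that add atoms: selenium dioxide, O=[Se]=O
Why: Riley oxidation; the 2-methyl group is vinylogously activated by the pyranone carbonyl and should be oxidised to the aldehyde, while the aryl methyl ethers and the rings are inert to SeO2.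

**Step 3**
Reactants: 6 dibromomethane; 7 tributyltin chloride
Product: 9 tributyl(dibromomethyl)stannane, via dibromomethyllithium 8 (not isolated)
Conditions: LiN(iPr)2 (LDA), THF, −78 °C; then Bu3SnCl, −78 °C to rt
Reagents that add atoms: none
Why: Deprotonation of dibromomethane gives a carbenoid that is stable at −78 °C for long enough to displace chloride at tin (alkylation of a stannyl chloride by an organolithium).

**Step 4**
Reactants: 5 6,7-dimethoxy-4-oxochromene-2-carbaldehyde; 9 tributyl(dibromomethyl)stannane
Product: 11 (E)-6,7-dimethoxy-2-[2-(tributylstannyl)vinyl]chromen-4-one, via tributyl(diiodomethyl)stannane 10 (not isolated)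
Conditions: CrCl2 (8 equiv), LiI (4 equiv), THF/DMF, rt, dark; work-up on Et3N-deactivated silica
Reagents that add atoms: none
Why: Takai-type olefination with a stannyl-substituted geminal dihalide; iodide exchange gives 10, CrCl2 turns it into a geminal dichromium reagent that adds to the aldehyde only (the chromone carbonyl is a vinylogous ester), and anti elimination from the less hindered adduct sets the E alkene.

**Step 5**
Reactants: 12 dimethyl squarate (3,4-dimethoxycyclobut-3-ene-1,2-dione)
Product: 13 rac-4-hydroxy-2,3-dimethoxycyclobut-2-en-1-one
Conditions: LiAlH(OtBu)3, THF, −78 to 0 °C; then cold H2O, neutral work-up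
Reagents that add atoms: none
Why: 1,2-Reduction of one of the two equivalent carbonyls by a bulky, mild hydride; the alkoxide formed should not be reduced again at low temperature, and the new stereocenter is racemic and is lost later.

**Step 6**
Reactants: 13 rac-4-hydroxy-2,3-dimethoxycyclobut-2-en-1-one
Product: 14 rac-4-chloro-2,3-dimethoxycyclobut-2-en-1-one
Conditions: PPh3, CCl4, CH2Cl2, 0 °C to rt; pentane trituration, filtration, used at once
Reagents that add atoms: carbon tetrachloride, ClC(Cl)(Cl)Cl
Why: Appel chlorination under neutral, anhydrous conditions; chloride displaces the alkoxyphosphonium group at C4, and if the ion pair dissociates the allyl cation should still recombine at C4 because that keeps the conjugated vinylogous ester.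

**Step 7**
Reactants: 14 rac-4-chloro-2,3-dimethoxycyclobut-2-en-1-one; 11 (E)-6,7-dimethoxy-2-[2-(tributylstannyl)vinyl]chromen-4-one
Product: 18 2-(2-hydroxy-3,4-dimethoxyphenyl)-6,7-dimethoxychromen-4-one, via alkenylcyclobutenone 15 (not isolated), via dienylketene 16 (not isolated), via cyclohexadienone 17 (not isolated)
Conditions: Pd2(dba)3 (2.5 mol %), tri(2-furyl)phosphine (10 mol %), 1,4-dioxane, 50 °C, then 100 °C
Reagents that add atoms: none
Why: Zerovalent palladium inserts into the allylic C4–Cl bond of 14 to give an oxocyclobutenyl complex of divalent palladium, and transmetalation from stannane 11 (eased by the weakly donating tri(2-furyl)phosphine) followed by reductive elimination forms the C5'–C6' bond with retention of the E alkene, giving 15. At 100 °C 15 opens reversibly by conrotatory 4π cleavage of its C1–C4 bond, and only the dienylketene isomer 16, in which the alkenyl group is cis to the ketene carbon, can react further, the other isomer reclosing to 15. Ring B is closed by a thermal disrotatory 6π electrocyclisation of 16 that joins the ketene carbon (future C2') to the chromone-bearing alkene carbon (future C1'), and dienone 17 tautomerises irreversibly to phenol 18. The closest known reaction type is the Stille coupling of 4-chlorocyclobutenones with alkenylstannanes followed by thermal ring expansion to phenols. No stereocenter is set, since the sp3 carbons of 15 and 17 both become aromatic carbons. The selectivity needed is coupling at C4 and not at C2 of the allyl-type palladium intermediate, which should hold because C4 is the unsubstituted terminus and coupling there keeps the conjugated vinylogous ester while C2 is blocked by its methoxy group; the connectivity of the cascade then places OH at C2' and the methoxy groups at C3' and C4'.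

**Step 8**
Reactants: 18 2-(2-hydroxy-3,4-dimethoxyphenyl)-6,7-dimethoxychromen-4-one
Product: 19 6,7-dimethoxy-2-(2,3,4-trimethoxyphenyl)chromen-4-one
Conditions: MeI, K2CO3, acetone, reflux
Reagents that add atoms: iodomethane, CI
Why: Williamson ether synthesis; the 2'-phenoxide is the only acidic site and should be methylated cleanly, the chromone and the existing ethers being inert.

**Compound list**

1 | 1-(2-hydroxy-4,5-dimethoxyphenyl)ethanone | CC(=O)c1cc(OC)c(OC)cc1O | starting material
2 | ethyl acetate | CCOC(C)=O | starting material
3 | 1-(2-hydroxy-4,5-dimethoxyphenyl)butane-1,3-dione | CC(=O)CC(=O)c1cc(OC)c(OC)cc1O | intermediate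
4 | 6,7-dimethoxy-2-methylchromen-4-one | Cc1cc(=O)c2cc(OC)c(OC)cc2o1 | intermediate
5 | 6,7-dimethoxy-4-oxochromene-2-carbaldehyde | O=Cc1cc(=O)c2cc(OC)c(OC)cc2o1 | intermediate
6 | dibromomethane | BrCBr | starting material
7 | tributyltin chloride | CCCC[Sn](Cl)(CCCC)CCCC | starting material
8 | dibromomethyllithium | [Li]C(Br)Br | intermediate
9 | tributyl(dibromomethyl)stannane | CCCC[Sn](CCCC)(CCCC)C(Br)Br | intermediate
10 | tributyl(diiodomethyl)stannane | CCCC[Sn](CCCC)(CCCC)C(I)I | intermediate
11 | (E)-6,7-dimethoxy-2-[2-(tributylstannyl)vinyl]chromen-4-one | CCCC[Sn](CCCC)(CCCC)/C=C/c1cc(=O)c2cc(OC)c(OC)cc2o1 | intermediate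
12 | dimethyl squarate (3,4-dimethoxycyclobut-3-ene-1,2-dione) | COC1=C(OC)C(=O)C1=O | starting material
13 | rac-4-hydroxy-2,3-dimethoxycyclobut-2-en-1-one | COC1=C(OC)C(O)C1=O | intermediate
14 | rac-4-chloro-2,3-dimethoxycyclobut-2-en-1-one | COC1=C(OC)C(Cl)C1=O | intermediate
15 | rac-2-[(E)-2-(2,3-dimethoxy-4-oxocyclobut-2-en-1-yl)vinyl]-6,7-dimethoxychromen-4-one | COC1=C(OC)C(/C=C/c2cc(=O)c3cc(OC)c(OC)cc3o2)C1=O | intermediate
16 | (3E,5E)-6-(6,7-dimethoxy-4-oxochromen-2-yl)-2,3-dimethoxyhexa-1,3,5-trien-1-one | O=C=C(OC)/C(OC)=C\C=C\c1cc(=O)c2cc(OC)c(OC)cc2o1 | intermediate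
17 | rac-2-(4,5-dimethoxy-6-oxocyclohexa-2,4-dien-1-yl)-6,7-dimethoxychromen-4-one | O=C1C(OC)=C(OC)C=CC1c2cc(=O)c3cc(OC)c(OC)cc3o2 | intermediate
18 | 2-(2-hydroxy-3,4-dimethoxyphenyl)-6,7-dimethoxychromen-4-one | COc1cc2oc(-c3ccc(OC)c(OC)c3O)cc(=O)c2cc1OC | intermediate
19 | 6,7-dimethoxy-2-(2,3,4-trimethoxyphenyl)chromen-4-one | COc1cc2oc(-c3ccc(OC)c(OC)c3OC)cc(=O)c2cc1OC | target

**Step count**

Total steps: 8. Longest linear sequence: 5 (steps 1, 2, 4, 7, 8).

**Steps most likely to fail**

Step 7. Transmetalation from the electron-poor vinylstannane may be slow, so that the labile chloride ionises and decomposes before it couples. Coupling at C2 of the palladium intermediate would lead to the regioisomeric ring B, and the ketene may be lost to dimerisation instead of closing. The fallback leaves the benzannulation and builds ring C last by classical flavone chemistry. It sets out from 1, which is condensed with 2,3,4-trimethoxybenzaldehyde (COc1ccc(C=O)c(OC)c1OC) under Claisen–Schmidt conditions (KOH, EtOH, rt) to the chalcone (E)-1-(2-hydroxy-4,5-dimethoxyphenyl)-3-(2,3,4-trimethoxyphenyl)prop-2-en-1-one F1. Oxidative cyclisation of this chalcone with catalytic I2 in DMSO at 130 °C should give the flavone directly, so the fallback comes back to the route at 19.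

Step 6. The alcohol and the chloride both ionise easily to a methoxy-stabilised allyl cation, and hydrolysis or loss of a methyl group from that cation would drain material to the cyclobutenedione; the chloride may also decompose on purification. The fallback changes the electrophile class. It sets out from 13, which is acetylated (Ac2O, pyridine, DMAP, CH2Cl2, 0 °C) to the less ionisable allylic ester 2,3-dimethoxy-4-oxocyclobut-2-en-1-yl acetate F2. This acetate is coupled with stannane 11 under allylic Stille conditions (Pd2(dba)3, tri(2-furyl)phosphine, LiCl, DMF, 50 °C, then 100 °C); the same oxocyclobutenyl-palladium intermediate and ring expansion follow, and the fallback comes back to the route at 18.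

Step 4. The very electrophilic aldehyde may be consumed by single-electron reduction and pinacol coupling with CrCl2 before the dichromium reagent forms, and the vinylstannane may lose tin by protonolysis on work-up. The fallback avoids chromium. It sets out from 5, which is homologated with dimethyl (1-diazo-2-oxopropyl)phosphonate (COP(=O)(OC)C(=[N+]=[N-])C(C)=O; K2CO3, MeOH, 0 °C) to the alkyne 2-ethynyl-6,7-dimethoxychromen-4-one F3. Radical hydrostannation of this alkyne (Bu3SnH, CCCC[SnH](CCCC)CCCC, catalytic AIBN, toluene, 80 °C, with a slight excess of Bu3SnH and prolonged heating to equilibrate to the E isomer) should place tin on the terminal carbon, and the fallback comes back to the route at 11.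

**Further compounds**

F1 | step 7 | (E)-1-(2-hydroxy-4,5-dimethoxyphenyl)-3-(2,3,4-trimethoxyphenyl)prop-2-en-1-one | COc1cc(O)c(C(=O)/C=C/c2ccc(OC)c(OC)c2OC)cc1OC
F2 | step 6 | 2,3-dimethoxy-4-oxocyclobut-2-en-1-yl acetate | COC1=C(OC)C(OC(C)=O)C1=O
F3 | step 4 | 2-ethynyl-6,7-dimethoxychromen-4-one | C#Cc1cc(=O)c2cc(OC)c(OC)cc2o1
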